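**Retrosynthetic overview**

1. Target ⇐ 12-bromo-8(17)-en-2-one decalin: the side chain by sp3–sp2 Negishi coupling (C12–C13) with a (Z)-vinyl iodide, the 7α-OH by SeO2 ene oxidation of the 8(17)-alkene, the 2α-OH by single-electron reduction of a C2 ketone.
2. Key disconnection: the 2-oxo-8(17)-ene trans-decalin ⇐ a 1-hydroxybicyclo[3.1.0]hexane carrying a (3E)-alkenyl chain. Oxidative radical ring expansion turns the cyclopentane into ring A (the cyclopropane CH2 becomes C1), the resulting radical closes ring B 6-endo, and Cu(II) terminates to C8=C17.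
3. Enabling feature (labdane numbering): in ring A the C2 oxygen is β to the quaternary C10 (C2–C1–C10), the retron of a 3-oxocycloalkyl radical from a cyclopropanol. C10 is tied through C5–C6–C7 to C8/C9 of ring B, so the same radical closes ring B and ends as the exocyclic alkene.
4. Cyclopropanol ⇐ Simmons–Smith reaction on a regiospecific silyl enol ether; chain by lactol methylenation and B-alkyl Suzuki coupling. A temporary cis-fused lactone (C19–O–C6) fixes C5 relative to C4 and is then opened, its ring oxygen staying on C19.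
5. Cyclopentenone ⇐ catalytic asymmetric Pauson–Khand reaction of methallyl 2-butynyl ether (sets quaternary C4; CO becomes the C2 oxygen). Ring order: cyclopentenone with temporary oxacycle → cyclopropane → ring A by expansion and ring B by cyclisation in one step.

Key step: step 11

Remark: labdane numbering (C1–C10 decalin, C17 exocyclic CH2, C18 4α-CH3, C19 CH2OAc, C20 10-CH3) locates atoms in all intermediates; the target is read as 19-acetoxylabda-8(17),13Z-diene-2α,7α,15-triol, (2R,4S,5R,7R,9R,10S).
Assumption: in step 2 the BINAP antipode is chosen that gives the (3aS) enone; (S)-BINAP is written. The cyclopropane in 7–17 is drawn for convex-face attack; either face would serve, since both centres are destroyed in step 11.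

**Route**

Step 1
Reactants: 1 2-butyn-1-ol; 2 3-chloro-2-methylprop-1-ene (methallyl chloride)
Product: 3 1-[(2-methylprop-2-en-1-yl)oxy]but-2-yne
Conditions: NaH, THF, 0 °C; then 2, n-Bu4NI (cat.), 0 °C → rt
Reagents that add atoms: none
Why: Williamson ether synthesis, the propargylic alkoxide displacing the reactive allylic chloride (SN2); no stereocentre is formed.

Step 2
Reactants: 3 1-[(2-methylprop-2-en-1-yl)oxy]but-2-yne
Product: 4 (3aS)-3a,6-dimethyl-3a,4-dihydro-1H-cyclopenta[c]furan-5(3H)-one
Conditions: [Rh(CO)2Cl]2 (3 mol %), (S)-BINAP (9 mol %), AgOTf (12 mol %), CO (1 atm), THF, 80 °C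
Reagents that add atoms: carbon monoxide, [C-]#[O+]
Why: catalytic asymmetric intramolecular Pauson–Khand reaction of an oxygen-tethered 1,6-enyne, in which the chiral Rh(I)–bisphosphine should select the enantioface of the 1,1-disubstituted alkene and so set the quaternary centre (C4) with its methyl and CH2O groups in place.

Step 3
Reactants: 4 (3aS)-3a,6-dimethyl-3a,4-dihydro-1H-cyclopenta[c]furan-5(3H)-one
Product: 5 (3aS)-3a,6-dimethyl-3a,4-dihydro-1H-cyclopenta[c]furan-1,5(3H)-dione
Conditions: CrO3, 3,5-dimethylpyrazole, CH2Cl2, −20 °C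
Reagents that add atoms: chromium trioxide, O=[Cr](=O)=O
Why: allylic oxidation of a cyclic allylic ether to the unsaturated lactone, the C1 methylene being the only position that is both allylic and α to oxygen.

Step 4
Reactants: 5 (3aS)-3a,6-dimethyl-3a,4-dihydro-1H-cyclopenta[c]furan-1,5(3H)-dione
Product: 6 (3aS,6aS)-3a,6-dimethyl-5-[(triethylsilyl)oxy]-3,3a,4,6a-tetrahydro-1H-cyclopenta[c]furan-1-one (cis-fused; H-6a and 3a-CH3 on the same face)
Conditions: RhCl(PPh3)3 (2 mol %), Et3SiH (1.5 equiv), THF, 50 °C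
Reagents that add atoms: triethylsilane, CC[SiH](CC)CC
Why: Rh-catalysed 1,4-hydrosilylation of the enone (the ketone should react in preference to the lactone), with hydrogen delivered to C6a syn to the 3a-methyl group because only the cis-fused bicyclo[3.3.0] framework can form; this sets C5 and fixes the silyl enol ether on the methyl-bearing side.

Step 5
Reactants: 6 (3aS,6aS)-3a,6-dimethyl-5-[(triethylsilyl)oxy]-3,3a,4,6a-tetrahydro-1H-cyclopenta[c]furan-1-one
Product: 7 (1S,2R,4R,6S)-2,6-dimethyl-4-[(triethylsilyl)oxy]-8-oxatricyclo[4.3.0.0^2,4]nonan-9-one (cyclopropane CH2 on the face of H-1 and 6-CH3)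
Conditions: Et2Zn, CH2I2, CH2Cl2, 0 °C → rt; pyridine/aq. NH4Cl work-up
Reagents that add atoms: diiodomethane, ICI
Why: Simmons–Smith (Furukawa) cyclopropanation of the electron-rich silyl enol ether, expected from the convex face of the cis-fused bicycle; the two new centres are of no later consequence.

Step 6
Reactants: 7 (1S,2R,4R,6S)-2,6-dimethyl-4-[(triethylsilyl)oxy]-8-oxatricyclo[4.3.0.0^2,4]nonan-9-one
Product: 8 (1S,2R,4R,6S)-2,6-dimethyl-4-[(triethylsilyl)oxy]-8-oxatricyclo[4.3.0.0^2,4]nonan-9-ol (lactol, both C9 epimers)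
Conditions: DIBAL-H (1.1 equiv), CH2Cl2, −78 °C; Rochelle salt
Reagents that add atoms: none
Why: partial reduction of the γ-lactone to the lactol, the tetrahedral aluminate being stable at −78 °C; the silyl cyclopropyl ether is inert.

Step 7
Reactants: 8 (1S,2R,4R,6S)-2,6-dimethyl-4-[(triethylsilyl)oxy]-8-oxatricyclo[4.3.0.0^2,4]nonan-9-ol
Product: 10 [(1R,2S,3S,5R)-2-ethenyl-1,3-dimethyl-5-[(triethylsilyl)oxy]bicyclo[3.1.0]hexan-3-yl]methyl acetate, via alcohol 9 (not isolated)
Conditions: Ph3PCH3Br, KHMDS, THF, 0 °C; 8, −78 → 0 °C; then Ac2O, DMAP (cat.), 0 °C → rt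
Reagents that add atoms: methyltriphenylphosphonium bromide (as its ylide), C[P+](c1ccccc1)(c1ccccc1)c1ccccc1.[Br-]; acetic anhydride, CC(=O)OC(C)=O
Why: Wittig methylenation of the ring-opened hydroxy aldehyde, which opens the temporary ring and leaves its oxygen on C19, followed by acylation of the alkoxide in the same flask; the non-stabilised ylide at low temperature should not epimerise the α-centre (C5).

Step 8
Reactants: 11 pent-3-yn-1-ol
Product: 12 5-bromopent-2-yne
Conditions: CBr4, PPh3, CH2Cl2, 0 °C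
Reagents that add atoms: carbon tetrabromide, BrC(Br)(Br)Br
Why: Appel bromination of a primary alcohol.

Step 9
Reactants: 12 5-bromopent-2-yne
Product: 14 (2E)-5-bromo-2-iodopent-2-ene, via alkenylzirconocene 13 (not isolated)
Conditions: Cp2Zr(H)Cl (1.5 equiv), THF, rt → 40 °C; then I2, 0 °C
Reagents that add atoms: iodine, II
Why: syn-hydrozirconation of the 2-alkyne under equilibrating conditions places zirconium on the less hindered methyl-bearing carbon, and iodinolysis with retention gives the E-iodide.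

Step 10
Reactants: 10 [(1R,2S,3S,5R)-2-ethenyl-1,3-dimethyl-5-[(triethylsilyl)oxy]bicyclo[3.1.0]hexan-3-yl]methyl acetate; 14 (2E)-5-bromo-2-iodopent-2-ene
Product: 16 [(1R,2S,3S,5R)-2-[(3E)-6-bromo-3-methylhex-3-en-1-yl]-1,3-dimethyl-5-[(triethylsilyl)oxy]bicyclo[3.1.0]hexan-3-yl]methyl acetate, via alkylborane 15 (not isolated)
Conditions: 9-BBN, THF, 0 °C → rt; then 14, PdCl2(dppf) (5 mol %), AsPh3 (10 mol %), Cs2CO3, DMF/H2O, rt
Reagents that add atoms: none
Why: anti-Markovnikov hydroboration of the monosubstituted alkene and B-alkyl Suzuki–Miyaura coupling with retention of the E geometry, oxidative addition choosing the vinyl iodide over the primary alkyl bromide.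

Step 11
Reactants: 16 [(1R,2S,3S,5R)-2-[(3E)-6-bromo-3-methylhex-3-en-1-yl]-1,3-dimethyl-5-[(triethylsilyl)oxy]bicyclo[3.1.0]hexan-3-yl]methyl acetate
Product: 20 12-bromo-2-oxo-13,14,15,16-tetranorlabd-8(17)-en-19-yl acetate (trans-decalin; 5α-H; 9α-H; 10β-CH3; 4α-CH3; 4β-CH2OAc), via cyclopropanol 17 (not isolated), via C10 radical 18 (not isolated), via C8 radical 19 (not isolated)
Conditions: TBAF (1.1 equiv), AcOH (1.2 equiv), DMF, 0 °C; then Mn(pic)3 (2.3 equiv; pic = pyridine-2-carboxylate, prepared beforehand), Cu(OAc)2 (1.0 equiv), degassed DMF (0.02 M), 0 °C → rt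
Reagents that add atoms: none
Why: Mn(III) oxidises the liberated cyclopropanol 17 to its alkoxy radical, whose β-scission of the internal cyclopropane bond (C2–C10) enlarges the five-membered ring by the former cyclopropane CH2 (C1) to the cyclohexanone ring A and leaves the tertiary β-keto radical 18 at C10 (a primary radical from external-bond cleavage would re-close on the carbonyl and drain into 18). The closest known reaction type is the Fe(III)- or Mn(III)-mediated ring expansion–radical cyclisation of 1-hydroxy- or 1-siloxybicyclo[n.1.0]alkanes, joined here to the Mn(III)/Cu(II) oxidative termination known from polyene radical cyclisations. Ring A thus arises by one-carbon ring expansion, and ring B is closed by 6-endo-trig addition of C10 to C9 through a chair transition state with the chain on C5 equatorial, which gives the tertiary radical 19 at C8. C10 (axial methyl, trans ring fusion) is controlled by the C5 stereocentre, and C9 (α-H, equatorial C11) by the E geometry of the C8=C9 bond, the substituent trans to C7 ending equatorial. Cu(II) traps 19 as an alkylcopper(III) species that loses the least hindered β-hydrogen from C17 to give the exocyclic 8(17)-alkene. The step needs 6-endo over 5-exo closure, secured by the fully substituted proximal alkene carbon C8 and the tertiary radical formed, and cyclisation ahead of oxidation of 18, favoured by the intramolecular closure and the low Cu(II) concentration.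

Step 12
Reactants: 20 12-bromo-2-oxo-13,14,15,16-tetranorlabd-8(17)-en-19-yl acetate
Product: 21 12-bromo-2α-hydroxy-13,14,15,16-tetranorlabd-8(17)-en-19-yl acetate
Conditions: SmI2 (3 equiv), THF/H2O, 0 °C
Reagents that add atoms: none
Why: single-electron (ketyl) reduction, in which protonation of the organosamarium intermediate should give the more stable equatorial 2α-alcohol, whereas hydride reagents would attack the α face (the β face is shielded by the syn-axial 10-CH3 and 4-CH2OAc) and give the 2β-epimer; the acetate and the alkyl bromide should be inert without HMPA or amine.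

Step 13
Reactants: 21 12-bromo-2α-hydroxy-13,14,15,16-tetranorlabd-8(17)-en-19-yl acetate
Product: 22 12-bromo-2α,7α-dihydroxy-13,14,15,16-tetranorlabd-8(17)-en-19-yl acetate
Conditions: SeO2 (0.5 equiv), t-BuOOH (3 equiv), CH2Cl2, rt
Reagents that add atoms: selenium dioxide, O=[Se]=O; tert-butyl hydroperoxide, CC(C)(C)OO
Why: SeO2 allylic oxidation (ene reaction, then [2,3]-sigmatropic shift) of the exocyclic alkene, which prefers the ring CH2 (C7) over the CH (C9) and delivers oxygen axially, that is 7α, as is usual for methylenecyclohexanes in trans-decalins.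

Step 14
Reactants: 22 12-bromo-2α,7α-dihydroxy-13,14,15,16-tetranorlabd-8(17)-en-19-yl acetate
Product: 23 12-bromo-2α,7α-bis[(triethylsilyl)oxy]-13,14,15,16-tetranorlabd-8(17)-en-19-yl acetate
Conditions: TESOTf, 2,6-lutidine, CH2Cl2, −78 → 0 °C
Reagents that add atoms: triethylsilyl trifluoromethanesulfonate, CC[Si](CC)(CC)OS(=O)(=O)C(F)(F)F
Why: silylation of both secondary alcohols (the triflate is needed for the axial allylic 7α-OH) so that no acidic proton quenches the organozinc in step 17.

Step 15
Reactants: 1 2-butyn-1-ol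
Product: 25 (2Z)-3-iodobut-2-en-1-ol, via vinylalanate 24 (not isolated)
Conditions: Red-Al, THF, 0 °C → rt; then I2, −78 → 0 °C
Reagents that add atoms: iodine, II
Why: hydroxyl-directed trans-hydroalumination of the propargylic alcohol (H to C2, Al to C3 in a five-membered alanate) and iodinolysis with retention give the Z-iodide.

Step 16
Reactants: 25 (2Z)-3-iodobut-2-en-1-ol
Product: 26 triethyl{[(2Z)-3-iodobut-2-en-1-yl]oxy}silane
Conditions: TESCl, imidazole, CH2Cl2, 0 °C
Reagents that add atoms: chlorotriethylsilane, CC[Si](Cl)(CC)CC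
Why: standard silylation of a primary allylic alcohol.

Step 17
Reactants: 23 12-bromo-2α,7α-bis[(triethylsilyl)oxy]-13,14,15,16-tetranorlabd-8(17)-en-19-yl acetate; 26 triethyl{[(2Z)-3-iodobut-2-en-1-yl]oxy}silane
Product: 28 2α,7α,15-tris[(triethylsilyl)oxy]labda-8(17),13Z-dien-19-yl acetate, via alkylzinc bromide 27 (not isolated)
Conditions: Zn dust (activated with BrCH2CH2Br/TMSCl), LiCl, THF, 50 °C; then 26, Pd(PPh3)4 (5 mol %), THF, rt → 45 °C
Reagents that add atoms: none
Why: zinc insertion into the primary bromide (tolerant of the acetate) and Negishi sp3–sp2 coupling, which retains the Z geometry of the vinyl iodide.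

Step 18
Reactants: 28 2α,7α,15-tris[(triethylsilyl)oxy]labda-8(17),13Z-dien-19-yl acetate
Product: 29 2α,7α,15-trihydroxylabda-8(17),13Z-dien-19-yl acetate (target)
Conditions: HF·pyridine, pyridine, THF, 0 °C → rt
Reagents that add atoms: none
Why: fluoride-mediated cleavage of the three triethylsilyl ethers under buffered conditions that should leave the neopentyl acetate and the allylic alcohols untouched.

**Compound list**

1 | 2-butyn-1-ol | CC#CCO | starting material
2 | 3-chloro-2-methylprop-1-ene | C=C(C)CCl | starting material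
3 | 1-[(2-methylprop-2-en-1-yl)oxy]but-2-yne | CC#CCOCC(C)=C | intermediate
4 | (3aS)-3a,6-dimethyl-3a,4-dihydro-1H-cyclopenta[c]furan-5(3H)-one | CC1=C2COC[C@@]2(C)CC1=O | intermediate
5 | (3aS)-3a,6-dimethyl-3a,4-dihydro-1H-cyclopenta[c]furan-1,5(3H)-dione | CC1=C2C(=O)OC[C@@]2(C)CC1=O | intermediate
6 | (3aS,6aS)-3a,6-dimethyl-5-[(triethylsilyl)oxy]-3,3a,4,6a-tetrahydro-1H-cyclopenta[c]furan-1-one | O=C1[C@H]2[C@@](C)(CO1)CC(O[Si](CC)(CC)CC)=C2C | intermediate
7 | (1S,2R,4R,6S)-2,6-dimethyl-4-[(triethylsilyl)oxy]-8-oxatricyclo[4.3.0.0^2,4]nonan-9-one | O=C1[C@H]2[C@@](C)(CO1)C[C@]3(O[Si](CC)(CC)CC)C[C@]23C | intermediate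
8 | (1S,2R,4R,6S)-2,6-dimethyl-4-[(triethylsilyl)oxy]-8-oxatricyclo[4.3.0.0^2,4]nonan-9-ol (C9 epimers) | OC1[C@H]2[C@@](C)(CO1)C[C@]3(O[Si](CC)(CC)CC)C[C@]23C | intermediate
9 | [(1R,2S,3S,5R)-2-ethenyl-1,3-dimethyl-5-[(triethylsilyl)oxy]bicyclo[3.1.0]hexan-3-yl]methanol | C=C[C@H]1[C@@](C)(CO)C[C@]2(O[Si](CC)(CC)CC)C[C@]12C | intermediate (not isolated)
10 | [(1R,2S,3S,5R)-2-ethenyl-1,3-dimethyl-5-[(triethylsilyl)oxy]bicyclo[3.1.0]hexan-3-yl]methyl acetate | C=C[C@H]1[C@@](C)(COC(C)=O)C[C@]2(O[Si](CC)(CC)CC)C[C@]12C | intermediate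
11 | pent-3-yn-1-ol | CC#CCCO | starting material
12 | 5-bromopent-2-yne | CC#CCCBr | intermediate
13 | [(2E)-5-bromopent-2-en-2-yl]chloridobis(cyclopentadienyl)zirconium | BrCC/C=C(C)/[Zr](Cl)(C1C=CC=C1)C1C=CC=C1 | intermediate (not isolated)
14 | (2E)-5-bromo-2-iodopent-2-ene | BrCC/C=C(C)/I | intermediate
15 | [(1R,2S,3S,5R)-2-[2-(9-borabicyclo[3.3.1]nonan-9-yl)ethyl]-1,3-dimethyl-5-[(triethylsilyl)oxy]bicyclo[3.1.0]hexan-3-yl]methyl acetate | C1CCC2CCCC1B2CC[C@H]3[C@@](C)(COC(C)=O)C[C@]4(O[Si](CC)(CC)CC)C[C@]34C | intermediate (not isolated)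
16 | [(1R,2S,3S,5R)-2-[(3E)-6-bromo-3-methylhex-3-en-1-yl]-1,3-dimethyl-5-[(triethylsilyl)oxy]bicyclo[3.1.0]hexan-3-yl]methyl acetate | BrCC/C=C(C)/CC[C@H]1[C@@](C)(COC(C)=O)C[C@]2(O[Si](CC)(CC)CC)C[C@]12C | intermediate
17 | [(1R,2S,3S,5R)-2-[(3E)-6-bromo-3-methylhex-3-en-1-yl]-5-hydroxy-1,3-dimethylbicyclo[3.1.0]hexan-3-yl]methyl acetate | BrCC/C=C(C)/CC[C@H]1[C@@](C)(COC(C)=O)C[C@]2(O)C[C@]12C | intermediate (not isolated)
18 | ring-expanded tertiary radical at C10: 5-(acetoxymethyl)-6-[(3E)-6-bromo-3-methylhex-3-en-1-yl]-1,5-dimethyl-3-oxocyclohexyl radical | BrCC/C=C(C)/CC[C@@H]1[C](C)CC(=O)C[C@]1(C)COC(C)=O | intermediate (not isolated)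
19 | bicyclic tertiary radical at C8 (trans-decalin; 8-methyl radical centre) | C[C]1CC[C@H]2[C@@](C)(COC(C)=O)CC(=O)C[C@]2(C)[C@H]1CCBr | intermediate (not isolated)
20 | 12-bromo-2-oxo-13,14,15,16-tetranorlabd-8(17)-en-19-yl acetate | C=C1CC[C@H]2[C@@](C)(COC(C)=O)CC(=O)C[C@]2(C)[C@H]1CCBr | intermediate
21 | 12-bromo-2α-hydroxy-13,14,15,16-tetranorlabd-8(17)-en-19-yl acetate | C=C1CC[C@H]2[C@@](C)(COC(C)=O)C[C@H](O)C[C@]2(C)[C@H]1CCBr | intermediate
22 | 12-bromo-2α,7α-dihydroxy-13,14,15,16-tetranorlabd-8(17)-en-19-yl acetate | C=C1[C@H](O)C[C@H]2[C@@](C)(COC(C)=O)C[C@H](O)C[C@]2(C)[C@H]1CCBr | intermediate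
23 | 12-bromo-2α,7α-bis[(triethylsilyl)oxy]-13,14,15,16-tetranorlabd-8(17)-en-19-yl acetate | C=C1[C@H](O[Si](CC)(CC)CC)C[C@H]2[C@@](C)(COC(C)=O)C[C@H](O[Si](CC)(CC)CC)C[C@]2(C)[C@H]1CCBr | intermediate
24 | sodium 2,2-bis(2-methoxyethoxy)-3-methyl-2,5-dihydro-1,2-oxaluminol-2-uide (cyclic vinylalanate) | CC1=CCO[Al-]1(OCCOC)OCCOC.[Na+] | intermediate (not isolated)
25 | (2Z)-3-iodobut-2-en-1-ol | I/C(C)=C\CO | intermediate
26 | triethyl{[(2Z)-3-iodobut-2-en-1-yl]oxy}silane | I/C(C)=C\CO[Si](CC)(CC)CC | intermediate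
27 | 12-(bromozincio)-2α,7α-bis[(triethylsilyl)oxy]-13,14,15,16-tetranorlabd-8(17)-en-19-yl acetate | C=C1[C@H](O[Si](CC)(CC)CC)C[C@H]2[C@@](C)(COC(C)=O)C[C@H](O[Si](CC)(CC)CC)C[C@]2(C)[C@H]1CC[Zn]Br | intermediate (not isolated)
28 | 2α,7α,15-tris[(triethylsilyl)oxy]labda-8(17),13Z-dien-19-yl acetate | C=C1[C@H](O[Si](CC)(CC)CC)C[C@H]2[C@@](C)(COC(C)=O)C[C@H](O[Si](CC)(CC)CC)C[C@]2(C)[C@H]1CC/C(C)=C\CO[Si](CC)(CC)CC | intermediate
29 | 2α,7α,15-trihydroxylabda-8(17),13Z-dien-19-yl acetate | C=C1[C@H](O)C[C@H]2[C@@](C)(COC(C)=O)C[C@H](O)C[C@]2(C)[C@H]1CC/C(C)=C\CO | target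

**Step count**

Total step count: 18. Longest linear sequence: 14 steps (steps 1–7, 10–14, 17, 18).

**Steps most likely to fail**

Step 11. The tertiary C10 radical may be oxidised by Cu(II) or Mn(III) before it cyclises, may close 5-exo, or the C8 radical may lose a ring hydrogen and give endocyclic alkenes.

Step 2. The hindered 1,1-disubstituted alkene may insert slowly and with eroded enantiofacial discrimination. The fallback replaces catalyst control by reagent-controlled separation. It sets out from 3: a stoichiometric Pauson–Khand reaction (Co2(CO)8, CH2Cl2; then NMO) gives the racemic enone F1. Oxazaborolidine-catalysed borane reduction ((S)-Me-CBS, BH3·SMe2) converts the two enantiomers into diastereomeric allylic alcohols that can be separated by chromatography. The diastereomer carrying the (3aS) centre, drawn as (3aS,5R)-3a,6-dimethyl-3,3a,4,5-tetrahydro-1H-cyclopenta[c]furan-5-ol F2, is re-oxidised with MnO2 to 4.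

Step 3. Oxidation at the electron-poor allylic ether position may stall, or it may attack the vinylic methyl group or over-oxidise. The fallback moves the oxidation behind the reduction of the alkene. It sets out from 4: hydrogenation (H2, Pd/C, EtOAc) gives the cis-fused ketone 3a,6-dimethylhexahydro-1H-cyclopenta[c]furan-5-one F3. RuCl3/NaIO4 oxidises the less hindered ether methylene to the keto lactone 3a,6-dimethyltetrahydro-1H-cyclopenta[c]furan-1,5-dione F4. Silylation under equilibrating conditions (TESOTf, Et3N, CH2Cl2), which favours the more substituted enol ether, returns the route to 6.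

**Further compounds**

F1 | step 2 | racemic 3a,6-dimethyl-3a,4-dihydro-1H-cyclopenta[c]furan-5(3H)-one | CC1=C2COCC2(C)CC1=O
F2 | step 2 | (3aS,5R)-3a,6-dimethyl-3,3a,4,5-tetrahydro-1H-cyclopenta[c]furan-5-ol | CC1=C2COC[C@@]2(C)C[C@H]1O
F3 | step 3 | (3aS,6aR)-3a,6-dimethylhexahydro-1H-cyclopenta[c]furan-5-one (cis-fused; C6 epimers) | C1[C@H]2[C@@](C)(CO1)CC(=O)C2C
F4 | step 3 | (3aS,6aR)-3a,6-dimethyltetrahydro-1H-cyclopenta[c]furan-1,5-dione (cis-fused; C6 epimers) | O=C1[C@H]2[C@@](C)(CO1)CC(=O)C2C
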